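The closed, stirred vessel held 0.064 M of starting material and 0.600 equiv of coupling partner, the limiting reagent if the two react one to one. This flask, followed so far as the north-west run, had 1.2 mM of added ligand, and the one earlier run, south, differed from it in having 0.80 mM.

in all of them: starting material 0.064 M; catalyst 2.3 mol%
- north-west: coupling partner 0.60 equiv; added ligand 1.2 mM; the very flask that is asked about, followed so far
- south: coupling partner 0.60 equiv; added ligand 0.80 mM; run made earlier
- flask: coupling partner 0.600 equiv; added ligand 1.2 mM

| run | time / min | target / % |
|---|---|---|
| north-west | 0.500 | 1 |
| north-west | 1.50 | 0 |
| north-west | 3.00 | 2 |
| north-west | 4.00 | 5 |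
| north-west | 6.00 | 4 |
| south | 0.833 | 1 |
| south | 1.50 | 3 |
| south | 3.00 | 3 |
| south | 6.00 | 9 |
| south | 10.0 | 16 |

(readings scatter by 1.5 percentage points)

- no earlier run changes the charge of catalyst; that part of a forecast is a guess
- no earlier run changes the charge of coupling partner; that part of a forecast is a guess

- factor on the rate of making target when 10% of the starting material are converted if coupling partner is charged twice over
- factor on the rate when 10% of the starting material are converted if catalyst is charged at 25 mol% instead

I asked first what the added ligand did. At 6.00 min the north-west run read 4% of target, and at 6.00 min the south run read 9%. That was a rate ratio of about 2.25, although c(added ligand) differed by a factor of 1.50.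

The catalyst charge was 1.47 mM, not far above the ligand charge. So I supposed that each added ligand tightly took one catalyst out of play. I called c(catalyst) charged minus c(added ligand) charged, 0.272 mM in this flask, the uncovered catalyst. The south run had 0.672 mM, a ratio of 2.47, and with a scatter of 1.5 percentage points the readings could not separate that from what they showed.

What then would 25 mol% of catalyst do? The charge became 16.0 mM, or 10.9 times the old one, but the uncovered catalyst became 14.8 mM. Taking the rate as proportional to it, I expected a factor of 54.4, which is more than the charge rose. No run tested this, so it remained my guess.

Doubling the coupling partner was a guess too. At 10% conversion the partner left rose from 0.500 to 1.10 equivalents, so first order gave 2.20.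

The forecast gave 1.6 for the partner and 8 for the catalyst, holding that “released ligand, aggregation or a half-order regime would reduce this”.

The flask gave 2.20 for the partner and 48.0 for the catalyst.

    starting material + coupling partner + catalyst → target + catalyst, rate k1*[starting material]*[coupling partner]*[catalyst]/(1 + ([starting material]/sat1)) (7.40 mM, k = 7210 /M²/min)
    catalyst + added ligand ⇌ idle complex A, settled at all times (K = 70000 /M)
    starting material + catalyst ⇌ idle complex B, settled at all times (K = 3.30 /M)

Pairing of catalyst with added ligand stood at 84 as equilibrium constant times c(added ligand) charged, far above the 0.21 for pairing with starting material at its charge, and at 1.50 min the flask held 77.5% of its catalyst as idle complex A and 22.5% as catalyst with idle complex B, where the uncovered catalyst had given 18.5%. In the flask with 25 mol%, at 10% conversion, idle complex A held 7.49%, and catalyst with idle complex B held 92.5%, where the uncovered catalyst gave 92.5%.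

The numbers in the tables stem from a simulated flask with made-up constants; scatter was added.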